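The readings are simulated from invented constants.

At late times alder's complex with two exchanged falls, from 20.7% at 3.00 min to 17.9% at 6.00 min, so it is an intermediate, made and then used up.

the same everywhere: starting complex 47 mM
- cedar: incoming ligand 34 mM; run made earlier
- alder: incoming ligand 320 mM; run made earlier
- dusk: incoming ligand 200 mM; time 6.0 min
- midnight: incoming ligand 94.0 mM; time 6.0 min
- winter: incoming ligand 50.0 mM; time 6.0 min
- noon: incoming ligand 25.0 mM; time 6.0 min

| run | time / min | complex with two exchanged / % |
|---|---|---|
| cedar | 0.500 | 0 |
| cedar | 1.50 | 0.4 |
| cedar | 3.00 | 1.2 |
| cedar | 4.00 | 2.3 |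
| cedar | 6.00 | 3.3 |
| alder | 0.500 | 3.6 |
| alder | 0.833 | 6.9 |
| alder | 1.50 | 14.4 |
| alder | 3.00 | 20.7 |
| alder | 6.00 | 17.9 |

(standard deviation of a reading: 0.5 percentage points)



- the flasks put in order of amount of complex with two exchanged, in percent of the starting complex charged, best first, at 6.0 min (dusk / midnight / winter / noon)
- the amount of complex with two exchanged, in percent of the starting complex charged of the flask you put first, at 6.0 min
- the amount of complex with two exchanged, in percent of the starting complex charged of the flask you put last, at 6.0 min

Time is the first setting you could turn: by hand, more time gives more of this complex, then less, and alder shows that. It is held at 6.0 min here, so ligand is what you turn. If each exchange goes in proportion to the incoming ligand, charge should act as time does. So define the equivalent time: a flask's time multiplied by its c(incoming ligand) and divided by the c(incoming ligand) of an earlier run. With the starting complex held at 47 mM, that run at that time should hold about what the flask holds.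

On alder, dusk gets 3.75 min, past 3.00 min. Reading between alder's points gives 20.0%. Midnight gets 1.76 min, a little past alder's 14.4% at 1.50 min, and winter and noon come lower, in order of charge.

But cedar, whose ligand charge is smaller than its starting complex, reads 3.3% at an alder time of 0.637 min, below alder's 3.6% at 0.500 min. So read noon on cedar, the run nearest its charge. Noon on cedar gets 4.41 min, which reads 2.51%.

The forecast, which “plotted the product against ligand exposure”, gives dusk > midnight > winter > noon, with 21% on top and 1.5% last. Its order is mine, and its low is below my figure.

The flasks give dusk > midnight > winter > noon, with 20.7% and 1.89%.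

    starting complex + incoming ligand ⇌ leaving ligand + complex with one exchanged (K = 29.0, k = 0.0380 L mol⁻¹ s⁻¹)
    complex with one exchanged + incoming ligand ⇌ leaving ligand + complex with two exchanged (K = 0.0800, k = 0.0300 L mol⁻¹ s⁻¹)
    complex with two exchanged + incoming ligand ⇌ leaving ligand + complex with three exchanged (K = 1.50, k = 0.0390 L mol⁻¹ s⁻¹)
    complex with three exchanged + incoming ligand ⇌ leaving ligand + complex with four exchanged (K = 0.0660, k = 0.0360 L mol⁻¹ s⁻¹)
    leaving ligand → by-product carried off (k = 0.0250 s⁻¹)

Dusk still holds 60% of its ligand at 6.00 min. Dusk's 3.75 min gave 20.0%, 0.70 percentage points below what it holds, and noon's 4.41 min gave 2.51%, 0.62 points above.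

Now read dusk at 2.5 min: its alder time is 1.56 min, next to alder's 14.4% at 1.50 min. Computed, dusk at that time holds 13.5% of the complex with two exchanged.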